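**Retrosynthetic overview**

1. Labels: ring A is the methoxy-dimethyl benzoyl ring. Ring B is the hexasubstituted ring, with B1 (diaryl ether O), B2 (lactone O), B3 (CH2OH), B4 (OH), B5 (phthalide C=O carbon) and B6 (lactol carbon). The strategy rests on ring B: oxygens para at B1 and B4, an oxygenated B2 and an alkylated B3 between them, and two adjacent one-carbon branches on B5/B6. This is the pattern of a hydroquinone made by ring expansion of a squarate-derived 4-alkenylcyclobutenone.
2. The (R)-lactol comes last, from dialdehyde 29, by enantioselective carbene-catalysed oxidation of the B5 formyl group in the presence of water. 29 comes from depsidone bis-acetal 28 by acid hydrolysis.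
3. The seven-membered depsidone lactone is closed by lactonisation (B2 oxygen onto the ring-A carboxyl) after O-arylation of the B1 phenoxide with ring-A iodonium salt 23, made from methyl 2,4-dihydroxy-3,6-dimethylbenzoate.
4. Ring B with its fused bis-acetal dihydrofuran is formed by thermal ring expansion of silyloxycyclobutenone 12. Compound 12 is assembled from dibenzyl squarate, (methoxymethoxy)methyllithium and lithiated 2,5-dimethoxy-2,5-dihydrofuran (from 3-bromofuran).
5. Ring order: ring A is bought; then the cyclobutenone; ring B and the fused dihydrofuran (step 5); the seven-membered lactone (step 15); the γ-lactol ring (step 17).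

Key step: step 5

Assumption: the lactol carbon of a 3-hydroxyphthalide can epimerise through its ring-opened formyl acid; it is taken to hold its configuration under neutral, aprotic, cold conditions, so it is created in the last step and the product is isolated without acid or base.

Remark: benzyl is used as the squarate ester group so that the B2 oxygen can be freed by hydrogenolysis in the presence of the acetals and MOM ethers; a MOM ether protects B4.

**Route**

Step 1
Reactants: 1 squaric acid
Product: 2 dibenzyl squarate (3,4-bis(benzyloxy)cyclobut-3-ene-1,2-dione)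
Conditions: BnOH (4 equiv), toluene, reflux, azeotropic removal of water
Reagents that add atoms: benzyl alcohol, OCc1ccccc1
Why: Fischer-type azeotropic esterification of the vinylogous diacid gives the dialkyl squarate, as for the dibutyl and diisopropyl esters.

Step 2
Reactants: 2 dibenzyl squarate; 3 tributyl[(methoxymethoxy)methyl]stannane
Product: 7 3-(benzyloxy)-4-[(methoxymethoxy)methyl]cyclobut-3-ene-1,2-dione, via (methoxymethoxy)methyllithium 4 (not isolated), via lithium alkoxide 5 (not isolated), via trifluoroacetate 6 (not isolated)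
Conditions: 3, n-BuLi, THF, −78 °C; then 2, THF, −78 °C; (CF3CO)2O, −78 °C; aq. NH4Cl, −78 °C → rt
Reagents that add atoms: water, O
Why: Tin–lithium exchange releases the alkoxymethyllithium, which adds once to a squarate carbonyl, and trifluoroacetylation of the alkoxide followed by hydrolytic loss of one benzyloxy group (the standard squarate 1,2-addition/rearrangement) gives the 3-alkoxy-4-alkylcyclobutenedione under conditions that spare the MOM ether.

Step 3
Reactants: 8 3-bromofuran
Product: 9 3-bromo-2,5-dimethoxy-2,5-dihydrofuran (cis/trans mixture)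
Conditions: Br2, MeOH, KOAc, −45 °C → rt
Reagents that add atoms: methanol, CO
Why: Clauson-Kaas oxidative 2,5-dimethoxylation turns the furan into the cyclic bis-acetal and leaves the vinyl bromide on the remaining C3=C4 double bond.

Step 4
Reactants: 9 3-bromo-2,5-dimethoxy-2,5-dihydrofuran; 7 3-(benzyloxy)-4-[(methoxymethoxy)methyl]cyclobut-3-ene-1,2-dione
Product: 12 3-(benzyloxy)-4-(2,5-dimethoxy-2,5-dihydrofuran-3-yl)-2-[(methoxymethoxy)methyl]-4-[(triethylsilyl)oxy]cyclobut-2-en-1-one (stereoisomer mixture), via vinyllithium 10 (not isolated), via lithium alkoxide 11 (not isolated)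
Conditions: 9, t-BuLi (2 equiv), Et2O, −78 °C; then 7, THF, −78 °C; Et3SiOTf (1.1 equiv), −78 °C; Et3N, then aq. NaHCO3
Reagents that add atoms: triethylsilyl trifluoromethanesulfonate, CC[Si](CC)(CC)OS(=O)(=O)C(F)(F)F
Why: Bromine–lithium exchange gives the vinyllithium, which undergoes 1,2-addition to the more electrophilic carbonyl of 7 (the one next to the benzyloxy carbon, the other being a vinylogous ester), and the lithium alkoxide is capped cold as its triethylsilyl ether before it can fragment.

Step 5
Reactants: 12 3-(benzyloxy)-4-(2,5-dimethoxy-2,5-dihydrofuran-3-yl)-2-[(methoxymethoxy)methyl]-4-[(triethylsilyl)oxy]cyclobut-2-en-1-one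
Product: 15 6-(benzyloxy)-1,3-dimethoxy-5-[(methoxymethoxy)methyl]-7-[(triethylsilyl)oxy]-1,3-dihydroisobenzofuran-4-ol (acetal stereoisomer mixture), via dienylketene 13 (not isolated), via cyclohexadienone 14 (not isolated)
Conditions: toluene (degassed, 0.02 M), 110 °C, argon
Reagents that add atoms: none
Why: Heating triggers conrotatory 4π electrocyclic opening of the C1–C4 bond of the cyclobutenone to dienylketene 13, the silyloxy donor rotating outward (torquoselectivity) so that the dihydrofuranyl group lies cis to the ketene. Disrotatory 6π electrocyclisation then joins the ketene carbon (B4) to the dihydrofuran alkene carbon (B5), closing the six-membered carbocycle (ring B) as cyclohexadienone 14, and enolisation of the ring-fusion hydrogen aromatises it to phenol 15. The closest known reaction type is the Moore rearrangement of squarate-derived 4-alkenyl-4-(silyloxy)cyclobutenones to monosilylated hydroquinones. The transient ring-fusion centre is destroyed on enolisation and the two acetal carbons are carried as a mixture, so no stereocentre has to be controlled. The step needs outward rotation of the oxygen and 6π closure in preference to ketene trapping; the strong donor at C4 secures the first, and the s-cis geometry enforced by the ring alkene, dilution and exclusion of nucleophiles and air secure the second. The differentiation of B1 (silyl ether) from B4 (free hydroxyl) follows from the regiochemistry of the addition in step 4.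

Step 6
Reactants: 15 6-(benzyloxy)-1,3-dimethoxy-5-[(methoxymethoxy)methyl]-7-[(triethylsilyl)oxy]-1,3-dihydroisobenzofuran-4-ol
Product: 16 6-(benzyloxy)-1,3-dimethoxy-4-(methoxymethoxy)-5-[(methoxymethoxy)methyl]-7-[(triethylsilyl)oxy]-1,3-dihydroisobenzofuran
Conditions: NaH, MOMCl, THF, 0 °C → rt
Reagents that add atoms: chloromethyl methyl ether, COCCl
Why: Williamson etherification of the sodium phenoxide masks the B4 hydroxyl so that only the B1 oxygen is arylated later, and the aryl silyl ether is stable to these conditions.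

Step 7
Reactants: 17 methyl 2,4-dihydroxy-3,6-dimethylbenzoate
Product: 18 methyl 2-hydroxy-4-methoxy-3,6-dimethylbenzoate
Conditions: MeI (1.1 equiv), K2CO3, acetone, reflux
Reagents that add atoms: iodomethane, CI
Why: The 4-hydroxyl is the only phenol not chelated to the ester, so mild-base Williamson methylation is selective for it.

Step 8
Reactants: 18 methyl 2-hydroxy-4-methoxy-3,6-dimethylbenzoate
Product: 19 methyl 4-methoxy-3,6-dimethyl-2-[(trifluoromethanesulfonyl)oxy]benzoate
Conditions: Tf2O, pyridine, CH2Cl2, 0 °C → rt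
Reagents that add atoms: trifluoromethanesulfonic anhydride, O=S(=O)(OS(=O)(=O)C(F)(F)F)C(F)(F)F
Why: O-sulfonylation of the phenol turns the C2 oxygen into a leaving group for palladium catalysis.

Step 9
Reactants: 19 methyl 4-methoxy-3,6-dimethyl-2-[(trifluoromethanesulfonyl)oxy]benzoate
Product: 20 methyl 4-methoxy-3,6-dimethyl-2-(trimethylstannyl)benzoate
Conditions: Me3SnSnMe3, Pd(PPh3)4 (5 mol %), LiCl, 1,4-dioxane, 100 °C
Reagents that add atoms: hexamethylditin, C[Sn](C)(C)[Sn](C)(C)C
Why: Palladium-catalysed stannylation of an aryl triflate with a distannane (oxidative addition helped by the ortho ester, chloride-promoted transmetalation) gives the arylstannane.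

Step 10
Reactants: 20 methyl 4-methoxy-3,6-dimethyl-2-(trimethylstannyl)benzoate
Product: 21 methyl 2-iodo-4-methoxy-3,6-dimethylbenzoate
Conditions: I2, CH2Cl2, 0 °C → rt
Reagents that add atoms: iodine, II
Why: Ipso iododestannylation is fast and site-specific, so iodine enters only at C2.

Step 11
Reactants: 21 methyl 2-iodo-4-methoxy-3,6-dimethylbenzoate
Product: 23 [5-methoxy-2-(methoxycarbonyl)-3,6-dimethylphenyl](2,4,6-trimethoxyphenyl)iodonium 4-methylbenzenesulfonate, via hydroxy(tosyloxy)iodoarene 22 (not isolated)
Conditions: mCPBA, TsOH·H2O, MeCN, 60 °C; then 1,3,5-trimethoxybenzene, rt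
Reagents that add atoms: 1,3,5-trimethoxybenzene, COc1cc(OC)cc(OC)c1; 4-methylbenzenesulfonic acid monohydrate, Cc1ccc(S(=O)(=O)O)cc1.O
Why: In this one-pot diaryliodonium synthesis the peracid and sulfonic acid oxidise the iodoarene to the trivalent-iodine species 22, which arylates the electron-rich trimethoxybenzene by electrophilic aromatic substitution.

Step 12
Reactants: 16 6-(benzyloxy)-1,3-dimethoxy-4-(methoxymethoxy)-5-[(methoxymethoxy)methyl]-7-[(triethylsilyl)oxy]-1,3-dihydroisobenzofuran; 23 aryl(2,4,6-trimethoxyphenyl)iodonium 4-methylbenzenesulfonate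
Product: 25 methyl 2-{[6-(benzyloxy)-1,3-dimethoxy-4-(methoxymethoxy)-5-[(methoxymethoxy)methyl]-1,3-dihydroisobenzofuran-7-yl]oxy}-4-methoxy-3,6-dimethylbenzoate, via cesium phenoxide 24 (not isolated)
Conditions: 16, CsF (1.2 equiv), DMF, rt; then 23, rt → 45 °C, argon
Reagents that add atoms: none
Why: Fluoride desilylation releases the oxidation-prone B1 phenoxide in the flask, and metal-free O-arylation by ligand coupling at the iodonium transfers the di-ortho-substituted, ester-bearing aryl group in preference to the electron-rich trimethoxyphenyl dummy, a reaction type that tolerates tetra-ortho-substituted diaryl ethers.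

Step 13
Reactants: 25 methyl 2-{[6-(benzyloxy)-1,3-dimethoxy-4-(methoxymethoxy)-5-[(methoxymethoxy)methyl]-1,3-dihydroisobenzofuran-7-yl]oxy}-4-methoxy-3,6-dimethylbenzoate
Product: 26 2-{[6-(benzyloxy)-1,3-dimethoxy-4-(methoxymethoxy)-5-[(methoxymethoxy)methyl]-1,3-dihydroisobenzofuran-7-yl]oxy}-4-methoxy-3,6-dimethylbenzoic acid
Conditions: n-PrSLi, HMPA, rt; then aq. NaH2PO4 (pH 4–5)
Reagents that add atoms: none
Why: SN2 dealkylation at the ester methyl group by thiolate cleaves the di-ortho-substituted benzoate, which resists saponification, without touching the acetals, MOM ethers or benzyl ether.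

Step 14
Reactants: 26 2-{[6-(benzyloxy)-1,3-dimethoxy-4-(methoxymethoxy)-5-[(methoxymethoxy)methyl]-1,3-dihydroisobenzofuran-7-yl]oxy}-4-methoxy-3,6-dimethylbenzoic acid
Product: 27 2-{[6-hydroxy-1,3-dimethoxy-4-(methoxymethoxy)-5-[(methoxymethoxy)methyl]-1,3-dihydroisobenzofuran-7-yl]oxy}-4-methoxy-3,6-dimethylbenzoic acid
Conditions: H2 (1 atm), Pd/C (10 wt %), EtOAc, rt
Reagents that add atoms: none
Why: Catalytic hydrogenolysis cleaves the aryl benzyl ether and frees the B2 phenol under neutral conditions that leave the MOM ethers, acetals and diaryl ether intact.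

Step 15
Reactants: 27 2-{[6-hydroxy-1,3-dimethoxy-4-(methoxymethoxy)-5-[(methoxymethoxy)methyl]-1,3-dihydroisobenzofuran-7-yl]oxy}-4-methoxy-3,6-dimethylbenzoic acid
Product: 28 protected depsidone bis-acetal (seven-membered lactone between the ring-A carboxyl and the B2 oxygen; B4 OMOM; B3 CH2OMOM; B5/B6 fused 1,3-dimethoxy-1,3-dihydrofuran; acetal stereoisomer mixture)
Conditions: DCC, DMAP (cat.), CH2Cl2 (0.005 M), rt
Reagents that add atoms: none
Why: Steglich-type carbodiimide activation of the acid and intramolecular acylation of the adjacent B2 phenol at high dilution closes the seven-membered depsidone lactone, the usual ring closure of hydroxy diaryl ether acids.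

Step 16
Reactants: 28 protected depsidone bis-acetal
Product: 29 depsidone dialdehyde (B5 and B6 formyl; B4 hydroxyl; B3 hydroxymethyl)
Conditions: 2 M H2SO4 (aq.), THF, 45 °C
Reagents that add atoms: water, O
Why: Aqueous acid hydrolyses the cyclic bis-acetal to the two formyl groups and cleaves both MOM ethers, the non-nucleophilic acid and excess water returning any benzylic cation to the alcohol while the hindered aryl lactone survives.

Step 17
Reactants: 29 depsidone dialdehyde
Product: 30 (R)-lactol target CNP0321962.1
Conditions: (5aR,10bS)-2-mesityl-5a,10b-dihydro-4H,6H-indeno[2,1-b][1,2,4]triazolo[4,3-d][1,4]oxazin-2-ium tetrafluoroborate (10 mol %; its antipode if the sense of induction proves opposite), i-Pr2NEt (10 mol %), 3,3',5,5'-tetra-tert-butyldiphenoquinone (1.1 equiv), H2O (3 equiv), CHCl3, 0 °C; neutral work-up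
Reagents that add atoms: water, O
Why: Proposed new method: the chiral triazolylidene adds to the B5 formyl group (held coplanar and activated by the hydrogen bond from the neutral B4 hydroxyl, whereas the B6 formyl is twisted between the ether oxygen and its neighbour), the hydroxy-enamine adduct is oxidised by the diphenoquinone to an acyl azolium, water adds reversibly to the B6 formyl to give a gem-diol whose two enantiotopic hydroxyls are differentiated by the chiral acyl azolium in an intramolecular 5-exo-trig acyl transfer that closes the γ-lactone and sets the (R)-lactol centre under catalyst control; the closest known reaction types are the carbene-catalysed oxidative enantioselective acetalisation of phthalaldehydes with carboxylic acids to phthalidyl esters and the carbene-catalysed dynamic kinetic acylation of 3-hydroxyphthalides.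

**Compound list**

1 | squaric acid | O=C1C(=O)C(O)=C1O | starting material
2 | dibenzyl squarate | O=C1C(=O)C(OCc2ccccc2)=C1OCc1ccccc1 | intermediate
3 | tributyl[(methoxymethoxy)methyl]stannane | CCCC[Sn](CCCC)(CCCC)COCOC | starting material
4 | (methoxymethoxy)methyllithium | [Li]COCOC | intermediate
5 | lithium 2,3-bis(benzyloxy)-1-[(methoxymethoxy)methyl]-4-oxocyclobut-2-en-1-olate | [Li+].[O-]C1(COCOC)C(=O)C(OCc2ccccc2)=C1OCc1ccccc1 | intermediate
6 | 2,3-bis(benzyloxy)-1-[(methoxymethoxy)methyl]-4-oxocyclobut-2-en-1-yl trifluoroacetate | O=C(OC1(COCOC)C(=O)C(OCc2ccccc2)=C1OCc1ccccc1)C(F)(F)F | intermediate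
7 | 3-(benzyloxy)-4-[(methoxymethoxy)methyl]cyclobut-3-ene-1,2-dione | O=C1C(=O)C(COCOC)=C1OCc1ccccc1 | intermediate
8 | 3-bromofuran | Brc1ccoc1 | starting material
9 | 3-bromo-2,5-dimethoxy-2,5-dihydrofuran (cis/trans mixture) | COC1OC(OC)C(Br)=C1 | intermediate
10 | (2,5-dimethoxy-2,5-dihydrofuran-3-yl)lithium | [Li]C1=CC(OC)OC1OC | intermediate
11 | lithium 2-(benzyloxy)-1-(2,5-dimethoxy-2,5-dihydrofuran-3-yl)-3-[(methoxymethoxy)methyl]-4-oxocyclobut-2-en-1-olate | [Li+].[O-]C1(C(=O)C(COCOC)=C1OCc2ccccc2)C3=CC(OC)OC3OC | intermediate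
12 | 3-(benzyloxy)-4-(2,5-dimethoxy-2,5-dihydrofuran-3-yl)-2-[(methoxymethoxy)methyl]-4-[(triethylsilyl)oxy]cyclobut-2-en-1-one (stereoisomer mixture) | CC[Si](CC)(CC)OC1(C(=O)C(COCOC)=C1OCc2ccccc2)C3=CC(OC)OC3OC | intermediate
13 | dienylketene: 3-(benzyloxy)-4-(2,5-dimethoxy-2,5-dihydrofuran-3-yl)-2-[(methoxymethoxy)methyl]-4-[(triethylsilyl)oxy]buta-1,3-dien-1-one, ketene chain cis to the dihydrofuranyl group | O=C=C(COCOC)/C(OCc1ccccc1)=C(/O[Si](CC)(CC)CC)C2=CC(OC)OC2OC | intermediate
14 | cyclohexadienone: 6-(benzyloxy)-1,3-dimethoxy-5-[(methoxymethoxy)methyl]-7-[(triethylsilyl)oxy]-3,3a-dihydroisobenzofuran-4(1H)-one | O=C1C(COCOC)=C(OCc3ccccc3)C(O[Si](CC)(CC)CC)=C2C(OC)OC(OC)C12 | intermediate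
15 | 6-(benzyloxy)-1,3-dimethoxy-5-[(methoxymethoxy)methyl]-7-[(triethylsilyl)oxy]-1,3-dihydroisobenzofuran-4-ol (acetal stereoisomer mixture) | COC1OC(OC)c2c1c(O)c(COCOC)c(OCc3ccccc3)c2O[Si](CC)(CC)CC | intermediate
16 | 6-(benzyloxy)-1,3-dimethoxy-4-(methoxymethoxy)-5-[(methoxymethoxy)methyl]-7-[(triethylsilyl)oxy]-1,3-dihydroisobenzofuran (acetal stereoisomer mixture) | COCOc1c(COCOC)c(OCc2ccccc2)c(O[Si](CC)(CC)CC)c2C(OC)OC(OC)c12 | intermediate
17 | methyl 2,4-dihydroxy-3,6-dimethylbenzoate | COC(=O)c1c(C)cc(O)c(C)c1O | starting material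
18 | methyl 2-hydroxy-4-methoxy-3,6-dimethylbenzoate | COC(=O)c1c(C)cc(OC)c(C)c1O | intermediate
19 | methyl 4-methoxy-3,6-dimethyl-2-[(trifluoromethanesulfonyl)oxy]benzoate | COC(=O)c1c(C)cc(OC)c(C)c1OS(=O)(=O)C(F)(F)F | intermediate
20 | methyl 4-methoxy-3,6-dimethyl-2-(trimethylstannyl)benzoate | COC(=O)c1c(C)cc(OC)c(C)c1[Sn](C)(C)C | intermediate
21 | methyl 2-iodo-4-methoxy-3,6-dimethylbenzoate | COC(=O)c1c(C)cc(OC)c(C)c1I | intermediate
22 | methyl 2-[hydroxy(tosyloxy)iodo]-4-methoxy-3,6-dimethylbenzoate | COC(=O)c1c(C)cc(OC)c(C)c1I(O)OS(=O)(=O)c1ccc(C)cc1 | intermediate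
23 | [5-methoxy-2-(methoxycarbonyl)-3,6-dimethylphenyl](2,4,6-trimethoxyphenyl)iodonium 4-methylbenzenesulfonate | COC(=O)c1c(C)cc(OC)c(C)c1[I+]c1c(OC)cc(OC)cc1OC.Cc1ccc(S(=O)(=O)[O-])cc1 | intermediate
24 | cesium 6-(benzyloxy)-1,3-dimethoxy-4-(methoxymethoxy)-5-[(methoxymethoxy)methyl]-1,3-dihydroisobenzofuran-7-olate | [Cs+].[O-]c1c(OCc2ccccc2)c(COCOC)c(OCOC)c2C(OC)OC(OC)c12 | intermediate
25 | methyl 2-{[6-(benzyloxy)-1,3-dimethoxy-4-(methoxymethoxy)-5-[(methoxymethoxy)methyl]-1,3-dihydroisobenzofuran-7-yl]oxy}-4-methoxy-3,6-dimethylbenzoate (acetal stereoisomer mixture) | COC(=O)c1c(C)cc(OC)c(C)c1Oc1c(OCc2ccccc2)c(COCOC)c(OCOC)c2C(OC)OC(OC)c12 | intermediate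
26 | 2-{[6-(benzyloxy)-1,3-dimethoxy-4-(methoxymethoxy)-5-[(methoxymethoxy)methyl]-1,3-dihydroisobenzofuran-7-yl]oxy}-4-methoxy-3,6-dimethylbenzoic acid (acetal stereoisomer mixture) | OC(=O)c1c(C)cc(OC)c(C)c1Oc1c(OCc2ccccc2)c(COCOC)c(OCOC)c2C(OC)OC(OC)c12 | intermediate
27 | 2-{[6-hydroxy-1,3-dimethoxy-4-(methoxymethoxy)-5-[(methoxymethoxy)methyl]-1,3-dihydroisobenzofuran-7-yl]oxy}-4-methoxy-3,6-dimethylbenzoic acid (acetal stereoisomer mixture) | OC(=O)c1c(C)cc(OC)c(C)c1Oc1c(O)c(COCOC)c(OCOC)c2C(OC)OC(OC)c12 | intermediate
28 | protected depsidone bis-acetal: seven-membered lactone between the ring-A carboxyl and the B2 oxygen, B4 OMOM, B3 CH2OMOM, B5/B6 fused 1,3-dimethoxy-1,3-dihydrofuran (acetal stereoisomer mixture) | COc1cc(C)c2c(c1C)Oc1c(c(COCOC)c(OCOC)c3c1C(OC)OC3OC)OC2=O | intermediate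
29 | depsidone dialdehyde: B5 and B6 formyl, B4 hydroxyl, B3 hydroxymethyl | COc1cc(C)c2c(c1C)Oc1c(c(CO)c(O)c(C=O)c1C=O)OC2=O | intermediate
30 | CNP0321962.1: depsidone with B3 hydroxymethyl, B4 hydroxyl, B5 lactone carbonyl and B6 (R)-configured lactol carbon | COc1cc(C)c2c(c1C)Oc1c(c(CO)c(O)c3c1[C@H](O)OC3=O)OC2=O | target

**Step count and risks**

Total step count: 17. Longest linear sequence: 11 steps (steps 1, 2, 4, 5, 6, 12–17; the ring-A branch, steps 7–11 and 12–17, is equally long).

Steps most likely to fail:

1. Step 17 (proposed new method). Three processes threaten it: carbene addition to the B6 instead of the B5 formyl group; direct hydrolysis of the acyl azolium followed by uncatalysed, non-selective ring closure; and epimerisation of the lactol through ring opening during isolation. The fallback sets out from dialdehyde 29 and replaces the catalytic desymmetrisation by stoichiometric oxidation and resolution. Pinnick mono-oxidation (NaClO2, 1.0 equiv, NaH2PO4, 2-methylbut-2-ene, t-BuOH/H2O, 0 °C) gives the formyl acid, which exists as its ring tautomer, the racemic lactol F1. F1 is freed from any regioisomeric lactol by reversed-phase chromatography and resolved by preparative supercritical-fluid chromatography on an immobilised polysaccharide chiral phase without acidic or basic modifier. The (R)-enantiomer is 30, where the fallback rejoins the route; the other enantiomer can be re-equilibrated and recycled.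

2. Step 4. The lithiated bis-acetal may undergo β-alkoxide elimination with ring opening before it adds, or the silyl triflate may activate an acetal. The fallback sets out from dione 7 and 3-bromofuran 8 and installs the acetal centres only after the carbon–carbon bond is made. Bromine–lithium exchange (n-BuLi, Et2O, −78 °C) gives the robust furan-3-yllithium F2, which adds to the same carbonyl of 7 to give lithium 2-(benzyloxy)-1-(furan-3-yl)-3-[(methoxymethoxy)methyl]-4-oxocyclobut-2-en-1-olate F3. Silylation with Et3SiOTf at −78 °C gives 3-(benzyloxy)-4-(furan-3-yl)-2-[(methoxymethoxy)methyl]-4-[(triethylsilyl)oxy]cyclobut-2-en-1-one F4. Clauson-Kaas methoxylation of the furan ring (Br2, MeOH, KOAc, −45 °C) then returns to the route at 12.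

3. Step 12. The electron-rich phenoxide may be oxidised by single-electron transfer to the iodonium salt, or ligand coupling may stall at the tetra-ortho-substituted ether. The fallback sets out from silyl ether 16 and aryl iodide 21 and uses copper catalysis instead of hypervalent iodine. CsF in DMF gives phenoxide 24, which undergoes Ullmann diaryl ether coupling with 21 (CuI, 2,2,6,6-tetramethylheptane-3,5-dione, Cs2CO3, NMP, 110 °C), the ortho ester assisting the copper insertion. It returns to the route at 25 and makes no compound outside the list (F0).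

Further compounds
F1 | step 17 | racemic lactol (racemate of 30) | COc1cc(C)c2c(c1C)Oc1c(c(CO)c(O)c3c1C(O)OC3=O)OC2=O
F2 | step 4 | furan-3-yllithium | [Li]c1ccoc1
F3 | step 4 | lithium 2-(benzyloxy)-1-(furan-3-yl)-3-[(methoxymethoxy)methyl]-4-oxocyclobut-2-en-1-olate | [Li+].[O-]C1(C(=O)C(COCOC)=C1OCc2ccccc2)c3ccoc3
F4 | step 4 | 3-(benzyloxy)-4-(furan-3-yl)-2-[(methoxymethoxy)methyl]-4-[(triethylsilyl)oxy]cyclobut-2-en-1-one | CC[Si](CC)(CC)OC1(C(=O)C(COCOC)=C1OCc2ccccc2)c3ccoc3
F0 | step 12 | none | none
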